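1. The north run cannot be slowing for lack of starting material: at 15.0 h its product stands at 32.0% of the charge, and 68.0% is unaccounted for by product.

| setting | north-east | north | south-east | delta | gamma | epsilon | eta | beta |
|---|---|---|---|---|---|---|---|---|
| starting material | 0.031 M | 0.47 M | 0.20 M | 0.20 M | 0.050 M | 0.20 M | 0.60 M | 0.20 M |
| precatalyst | 2.3 mol% | 2.3 mol% | 1 mol% | 3 mol% | 1.2 mol% | 0.6 mol% | 1.5 mol% | 2.3 mol% |
| remark | run made earlier | run made earlier | run made earlier |  |  |  |  |  |
| time |  |  |  | 30 h | 30 h | 30 h | 30 h | 30 h |

| run | time / h | product / % |
|---|---|---|
| north-east | 1.33 | 3.4 |
| north-east | 3.00 | 7.9 |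
| north-east | 6.00 | 14.1 |
| north-east | 15.0 | 24.2 |
| north | 1.33 | 9.3 |
| north | 3.00 | 19.1 |
| north | 6.00 | 27.5 |
| north | 15.0 | 32.0 |
| south-east | 4.00 | 9.2 |
| south-east | 8.00 | 12.9 |
| south-east | 12.0 | 12.4 |
| south-east | 15.0 | 13.9 |

(standard deviation of a reading: 0.3 percentage points)

- the earlier runs were read with a standard deviation of 0.3 percentage points

- ranking by amount of product, in percent of the starting material charged, from high to low, at 30 h (delta / gamma / epsilon / eta / beta)
- the amount of product, in percent of the starting material charged of the flask you put first, at 30 h
- the amount of product, in percent of the starting material charged of the flask you put last, at 30 h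

2. A bench rule fits this: count turnovers. With its last reading taken as the plateau, the north run gives 13.9, the turnover number, defined as plateau product in percent of the charge over precatalyst in mol%. The south-east run, at a different loading and concentration, reads 13.9. So, for these flasks at this one temperature, I take the ceiling on product as this number, read with its scatter, times the loading.

3. My ceilings are 41.7% for delta, 32.0% for beta, 20.9% for eta, 16.7% for gamma and 8.35% for epsilon.

4. The rule stops working where a flask has not reached its plateau. The north-east run reads 75.6% of its ceiling at 15.0 h. Its shortfall falls between 6.00 h and 15.0 h with a half-life of 7.51 h, as a reading. The asked time is 3.99 such half-lives, so my estimate of the shortfall for a flask as slow as the north-east run is about 6.27%. Gamma is the most dilute of the asked flasks, so I place it nearest this border. Gamma's [starting material] is 1.61 times that of the north-east run, and at the same loading the richer north run started faster than the north-east run. My estimate therefore puts gamma between 15.6% and its ceiling, and that range leaves my order unchanged.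

5. The forecast gives delta > beta > eta > gamma > epsilon, with 43.5% and 8.4%, on the ground that “The plateau therefore follows mol% catalyst, not concentration”. Its order is mine, and its top stands 1.8 points above my ceiling for delta.

6. The simulation gives delta > beta > eta > gamma > epsilon, with 41.6% and 8.33%.

    catalyst intermediate → spent catalyst (k = 0.00720 min⁻¹)
    catalyst intermediate ⇌ free catalyst + product (K = 18.0 M, k = 0.100 min⁻¹)
    precatalyst → free catalyst (k = 0.0510 min⁻¹)
    starting material + free catalyst → catalyst intermediate (k = 1.20 M⁻¹ min⁻¹)

Delta reaches 13.9 turnovers, and gamma gives 16.4%. The main reason for delta's ceiling is the turning of catalyst intermediate into spent catalyst: without that step, delta goes from 41.6% to >99.9%. Each pass through catalyst intermediate either releases product or loses the catalyst, and the forward constants stand at 13.9 to one. For a further flask, like epsilon but with 1.5 mol% of precatalyst, the turnover number puts the ceiling at 20.8%; that flask gives 20.8%, with 78% of the starting material still there, unbound.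

The data are calculated with constants of no real substance, and the scatter is random.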